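The data are simulated for substances that don't exist.

- The reading came at 8.0 min, and ash had stopped moving long before such a time, standing at 65.5% at 2.00 min and 65.5% at 4.00 min. What I needed was the side of the crossing on which each flask lay.

| flask | solid substrate | reagent | remark | time |
|---|---|---|---|---|
| cedar | 5.0 × 10⁻⁴ M | 0.51 mM | run made earlier |  |
| larch | 5.0 × 10⁻⁴ M | 0.74 mM | run made earlier |  |
| ash | 5.0 × 10⁻⁴ M | 1.1 mM | run made earlier |  |
| zeta | 5.0 × 10⁻⁴ M | 0.400 mM |  | 8.0 min |
| epsilon | 5.0 × 10⁻⁴ M | 0.500 mM |  | 8.0 min |
| gamma | 5.0 × 10⁻⁴ M | 1.25 mM |  | 8.0 min |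

- cedar (time / min: first product / %): 0.333: 50.0; 1.00: 75.9; 2.00: 87.7; 3.00: 91.7; 4.00: 93.6
- larch (time / min: first product / %): 0.333: 64.8; 1.00: 80.7; 2.00: 83.0; 3.00: 84.3; 4.00: 83.9
- ash (time / min: first product / %): 0.333: 62.6; 0.667: 64.3; 1.00: 64.9; 2.00: 65.5; 4.00: 65.5

(scatter of a reading: 0.5 percentage points)

- solid substrate is a solid; its amount is given per volume of the solution
- what may be going on: starting material + reagent -> first product; reagent + first product <-> bis adduct; solid substrate <-> starting material; reagent <-> dormant form
- at the start none of the solid substrate is in solution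

1. first product at the end, in percent of the solid substrate charged, for each flask in turn (zeta, epsilon, gamma)

- The crossing lay where reagent charged equalled solid substrate charged, 0.5 mM. Below it reagent was the limiting reagent, and above it surplus reagent could carry first product on to bis adduct.
- I carried one quantity, the plateau quotient: [bis adduct] / ([first product] × [spare reagent]), where spare reagent is the charge minus what first product and bis adduct hold. Taking all the solid as consumed, ash gave 1.23 mM⁻¹, and larch, a different charge, gave 1.20 mM⁻¹.
- Zeta, at 0.400 mM, lay below the crossing, so by hand its ceiling was the charge ratio, 80.0%.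
- Epsilon, at 0.500 mM, lay on the crossing with a ceiling of 100%, but cedar, just above it, was still climbing at 93.6% at 4.00 min, so I expected epsilon to fall short of that ceiling.
- Gamma, at 1.25 mM, lay above the crossing, and the quotient gave it 0.202 mM of bis adduct, so 59.7% first product.
- The forecast gave 79.8%, 96.2% and 60.1%, holding that “no reagent is lost and any dormant form only buffers it”. My gamma figure lay 0.40 percentage points below its own.
- The flasks gave 80.0%, 96.5% and 59.4%, each within the forecast's margin.

    starting material + reagent → first product (k = 750 L mol⁻¹ s⁻¹)
    reagent + first product ⇌ bis adduct (K = 3500 L mol⁻¹, k = 570 L mol⁻¹ s⁻¹)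
    solid substrate ⇌ starting material, rate k3*(cs3 - [starting material]) while solid is left; crystals form when [starting material] > cs3 (solubility = 0.160 mM, k = 5.30 s⁻¹)
    reagent ⇌ dormant form (K = 1.80, k = 0.120 s⁻¹)

- In zeta at 8.00 min, reagent had a half-life of 0.15 min against starting material, while first product's half-life by the forward step to bis adduct alone was 25 h, far longer than the 8.0 min of the run. With spare reagent counted as reagent plus dormant form, the plateau quotient came to 1.25 mM⁻¹ in gamma and 1.24 mM⁻¹ in epsilon at 8.00 min.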